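The runs were generated by integration on assumed constants; scatter was added.

A small charge of 0.010 M gave 54.3% ring, and a charge twice as large gave less, 38.5%.

| flask | starting material | remark | time |
|---|---|---|---|
| dusk | 0.020 M | run made earlier |  |
| autumn | 0.010 M | run made earlier |  |
| midnight | 0.015 M | run made earlier |  |
| south | 0.020 M | a closed flask charged with all of it at once and left for 4.0 h | 4.0 h |
| west | 0.020 M | a tube with plug flow, the mixed feed as stated, residence time 4.0 h | 4.0 h |
| east | 0.020 M | one stirred flow tank at steady state, fed with the mixture as stated, mean residence time 4.0 h |  |

| run | time / h | ring / % | open dimer / % |
|---|---|---|---|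
| dusk | 0.167 | 33.2 | 45.4 |
| dusk | 0.500 | 38.2 | 44.0 |
| dusk | 0.833 | 38.5 | 43.8 |
| dusk | 1.33 | 39.1 | 43.9 |
| dusk | 2.00 | 38.2 | 44.1 |
| dusk | 2.50 | 38.8 | 43.9 |
| autumn | 0.417 | 52.8 | 35.0 |
| autumn | 0.667 | 54.2 | 35.6 |
| autumn | 1.00 | 54.3 | 36.0 |
| autumn | 2.00 | 54.3 | 36.0 |
| autumn | 3.00 | 54.4 | 35.7 |
| autumn | 5.00 | 54.3 | 35.5 |
| midnight | 0.417 | 43.9 | 40.7 |
| midnight | 0.667 | 45.0 | 41.2 |
| midnight | 1.00 | 45.0 | 41.3 |
| midnight | 2.00 | 45.0 | 40.8 |
| midnight | 3.00 | 45.1 | 40.4 |
| midnight | 5.00 | 44.8 | 40.8 |

(each reading ± 0.3 percentage points)

- a species is counted by the starting material in it: one open dimer or side product counts as two
- a species is counted by the starting material in it: one open trimer counts as three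
- the stated concentrations are those of everything mixed, before any reaction; amounts are the same in each set-up
- the earlier runs were read with a standard deviation of 0.3 percentage points
- the earlier runs were made in a closed, stirred flask

- the set-up with the highest share of ring in all that became ring or open dimer or open trimer or side product, at the outlet or at the end ("none" if the first two lie within 2 percentage points) (south / west / east / none)
- share of ring in all that became ring or open dimer or open trimer or side product, at the outlet or at the end, south
- share of ring in all that became ring or open dimer or open trimer or side product, at the outlet or at the end, west
- share of ring in all that became ring or open dimer or open trimer or side product, at the outlet or at the end, east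

I read the ring column at its plateau, charge against charge. Ring closure looked first order in [starting material] and coupling second order, so what matters is the [starting material] present at each moment.

In a closed flask [starting material] falls through every value below the charge. Going from autumn to midnight therefore adds only the range between them, and the extra ring per extra starting material, 26.4%, is the closing share near 0.0125 M. From midnight to dusk it drops to 19.0%.

The first pair reads 0.00448 M for C×, the crossover concentration: the [starting material] at which closure and coupling consume it equally fast, so that the closing share is C× over the sum of C× and [starting material].

South and west pass through the falling concentrations of dusk, which was flat long before 4.0 h, so I expected about 38.5% in both. At 0.167 h dusk still lacked 0.00106 M of ring. That is ring still to come, not starting material left, since part of what remains couples instead; by the closing share it needs 0.00120 M of [starting material] at that reading. From there I integrated both rates and got a closure constant of 8.12 h⁻¹. The balance of east then holds [starting material] near 5.49 × 10⁻⁴ M, a closing share of 89.1%. So I chose east.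

The forecast also chose east, with 38.6% for south, 38.6% for west and 88.5% for east, reading “first-order ring closure competing with second-order coupling”.

The flask gave east: 38.5% in south, 38.5% in west, 81.5% in east.

    starting material + ring → side product (k = 0.00580 M⁻¹ s⁻¹)
    starting material → decomposition product (k = 4.10 × 10⁻⁷ s⁻¹)
    2 starting material → open dimer (k = 0.180 M⁻¹ s⁻¹)
    starting material → ring (k = 0.00200 s⁻¹)
    starting material + open dimer → open trimer (k = 0.0830 M⁻¹ s⁻¹)

West began at 0.020 M, where C× gives a closing share of 18.3%. East, a pseudo-high dilution, stood at 5.76 × 10⁻⁴ M, where it gives 88.6%. Back-mixing is part of that difference: with it taken away, the share in east goes from 81.5% to 38.5%. The largest single effect on the gap between west and east is the passing of two starting material into open dimer: with that step taken away, west minus east goes from −43 percentage points to 4.3 points.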